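**Retrosynthetic overview**

1. The vanillate and the 9-hydroxyl are installed last and together: palladium-catalysed cis-1,4-addition of vanillic acid to an 8α,9α-vinyl epoxide, which comes from site- and face-selective epoxidation of a trans-fused dauca-6,8-dien-4β-ol (late oxidation of ring B, as in the presumed biogenesis).
2. The dienol is disconnected across both rings at once to an acyclic 10-oxo-α-farnesene-type (6E,9Z)-trienone. The two bonds broken, C4–C5 and C1–C10 (daucane numbering), are the two bonds made when the farnesyl chain is cyclised to the daucane skeleton, formed by anti addition across the central E-olefin.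
3. Forward order of ring formation, in one operation: ring A (five-membered, C4–C5) first, giving the tertiary C1 cation; ring B (seven-membered, C1–C10) second by capture with the diene terminus; loss of H6 ends the cascade. The carbonyl carbon takes the place of the enzymatic C4 cation, so the tertiary carbinol is formed in the same step.
4. The trienone comes from 3-methylbutan-2-one and a (2E,5Z)-trienyl bromide, assembled from prop-2-yn-1-ol (carboalumination) and (Z)-3-methylpent-2-en-4-yn-1-ol.

Numbering and descriptors: daucane numbering throughout, also for the acyclic precursor. C1 = ring-fusion carbon with the angular methyl, C2/C3 = ring-A CH2, C4 = carbinol carbon with the isopropyl group, C5 = ring-fusion CH, C6–C10 = remaining ring-B carbons (C8 carries the methyl). β = face of the C1 methyl; α = opposite face. Target: 4β-OH, H5 α, 6α-acyloxy, 9α-OH = (1R,4R,5S,6S,9S).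

Assumption: the sense of induction of the chiral aluminium promoter in step 6 cannot be predicted with certainty; whichever ligand enantiomer delivers the drawn series is used, as judged from the first run.

**Route**

Step 1
Reactants: 1 (Z)-3-methylpent-2-en-4-yn-1-ol
Product: 2 (Z)-3-methylpent-2-en-4-yn-1-yl acetate
Conditions: Ac2O, pyridine, 4-(dimethylamino)pyridine (2 mol%), CH2Cl2, 0 °C → rt
Reagents that add atoms: acetic anhydride, CC(=O)OC(C)=O
Why: Acylation (esterification) of the primary allylic alcohol under nucleophilic catalysis gives the allylic electrophile for step 2 without touching the Z-enyne, and no stereocentre is formed.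

Step 2
Reactants: 3 prop-2-yn-1-ol; 2 (Z)-3-methylpent-2-en-4-yn-1-yl acetate
Product: 5 (2E,5Z)-2,6-dimethylocta-2,5-dien-7-yn-1-ol, via alkenylalane 4 (not isolated)
Conditions: 3, Me3Al (3 equiv), Cp2ZrCl2 (25 mol%), CH2Cl2, 0 °C → rt, 12 h; volatiles removed; then 2, Pd(PPh3)4 (5 mol%), THF, 0 °C → rt; aq. potassium sodium tartrate
Reagents that add atoms: trimethylaluminium, C[Al](C)C
Why: Negishi zirconium-catalysed carboalumination adds methyl and aluminium syn across the alkyne (methyl to the internal carbon), which fixes the 2E olefin, and the alkenylalane is then joined to the primary terminus of the allyl acetate by palladium-catalysed allyl–alkenyl cross-coupling (Negishi coupling), the Z geometry of the enyne being kept because the allylpalladium unit cannot isomerise through its fully substituted terminus.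

Step 3
Reactants: 5 (2E,5Z)-2,6-dimethylocta-2,5-dien-7-yn-1-ol
Product: 6 (2E,5Z)-2,6-dimethylocta-2,5,7-trien-1-ol
Conditions: H2 (1 atm), Pd/CaCO3 poisoned with Pb(OAc)2, quinoline, EtOAc, 0 °C → rt, stopped at 1 equiv H2
Reagents that add atoms: none
Why: Lindlar-type semihydrogenation over lead-poisoned palladium stops at the alkene for the terminal alkyne and leaves the two trisubstituted olefins, whose geometry is already fixed, unchanged.

Step 4
Reactants: 6 (2E,5Z)-2,6-dimethylocta-2,5,7-trien-1-ol
Product: 7 (2E,5Z)-1-bromo-2,6-dimethylocta-2,5,7-triene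
Conditions: CBr4, PPh3, CH2Cl2, −20 → 0 °C; used at once
Reagents that add atoms: tetrabromomethane, BrC(Br)(Br)Br
Why: Appel reaction, in which bromide displaces the alkoxyphosphonium ion by SN2 under neutral conditions, gives the primary allylic bromide without allylic transposition or isomerisation of the skipped triene.

Step 5
Reactants: 8 3-methylbutan-2-one; 7 (2E,5Z)-1-bromo-2,6-dimethylocta-2,5,7-triene
Product: 10 (6E,9Z)-2,6,10-trimethyldodeca-6,9,11-trien-3-one, via lithium enolate 9 (not isolated)
Conditions: 8, LiN(iPr)2 (1.05 equiv), THF, −78 °C, 30 min; then 7 (0.9 equiv), −78 → −20 °C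
Reagents that add atoms: none
Why: Enolate alkylation, in which LiN(iPr)2 removes a methyl proton of the ketone under kinetic control and the lithium enolate displaces the primary allylic bromide by SN2, places the isopropyl ketone (C4) in 1,5-relation to the distal carbon (C5) of the E-olefin; no stereocentre is formed.

Step 6
Reactants: 10 (6E,9Z)-2,6,10-trimethyldodeca-6,9,11-trien-3-one
Product: 13 (1R,4R,5R)-dauca-6,8-dien-4-ol, via cyclopentyl cation zwitterion 11 (not isolated), via allyl cation zwitterion 12 (not isolated)
Conditions: Me3Al (1.2 equiv), C2-symmetric TfNHCH(Ph)CH(Ph)NHTf (1.25 equiv, enantiomer chosen for the 1R,4R,5R configuration of 13), toluene, 80 °C, 3 h, giving MeAl[TfNCH(Ph)CH(Ph)NTf]; then 10 (0.005 M), CH2Cl2, −78 → −30 °C; aq. potassium sodium tartrate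
Reagents that add atoms: none
Why: Proposed new method: the chiral methylaluminium bis(sulfonamide) binds the ketone oxygen syn to the CH2 arm, the distal carbon C5 of the E-trisubstituted olefin adds to the activated carbonyl carbon C4 to close ring A (a stepwise Prins closure of the kind known for alkylaluminium-halide-promoted cyclisation of γ,δ-unsaturated ketones to cyclopentanol zwitterions), the tertiary C1 cation of 11 is captured on the opposite face by the terminal CH2 (C10) of the Z-diene to close ring B (anti addition across the E-olefin as in cationic polyene cyclisation, hence the trans ring fusion with C1-methyl β and H5 α), the isopropyl group takes the position anti to the C6 branch so that the C4 oxygen ends β (4R), the allyl cation of 12 loses H6 to the aluminium alkoxide to give the 6,8-diene, and the C2-symmetric ligand selects one enantiotopic face of the olefin for the first bond; the closest known reaction types are the Lewis-acid Prins or carbonyl-ene cyclisation, the Johnson-type cationic polyene cyclisation and enantioselective reactions promoted by this class of chiral aluminium Lewis acid.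

Step 7
Reactants: 13 (1R,4R,5R)-dauca-6,8-dien-4-ol
Product: 14 (1R,4R,5R,8R,9S)-8,9-epoxydauc-6-en-4-ol
Conditions: mCPBA (1.05 equiv), NaHCO3, CH2Cl2, −30 °C; aq. Na2S2O3; used crude
Reagents that add atoms: 3-chloroperoxybenzoic acid, OOC(=O)c1cccc(Cl)c1
Why: Prilezhaev epoxidation, in which the peracid reacts fastest with the more electron-rich trisubstituted C8=C9 bond of the diene and from the α face, away from the angular C1 methyl that covers the β face of ring B, sets C8 (R) and C9 (S).

Step 8
Reactants: 14 (1R,4R,5R,8R,9S)-8,9-epoxydauc-6-en-4-ol; 15 4-hydroxy-3-methoxybenzoic acid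
Product: 16 (1R,4R,5S,6S,9S)-4,9-dihydroxydauc-7-en-6-yl 4-hydroxy-3-methoxybenzoate
Conditions: 15 (1.1 equiv), tris(dibenzylideneacetone)dipalladium Pd2(dba)3 (2.5 mol%), PPh3 (12 mol%), THF, 0 °C → rt
Reagents that add atoms: none
Why: Palladium-catalysed 1,4-addition of a carboxylic acid to a cyclic vinyl epoxide (Tsuji–Trost type), in which zerovalent palladium ionises the allylic C8–O bond with inversion, the alkoxide formed deprotonates only the carboxylic acid (pKa 4.5 against 9 for the phenol) and the carboxylate attacks the less substituted allyl terminus C6 anti to palladium, puts the ester on the α face cis to the retained 9α-hydroxyl (6S, 9S) and moves the olefin to C7=C8.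

**Compound list**

1 | (Z)-3-methylpent-2-en-4-yn-1-ol | C#C/C(C)=C\CO | starting material
2 | (Z)-3-methylpent-2-en-4-yn-1-yl acetate | C#C/C(C)=C\COC(C)=O | intermediate
3 | prop-2-yn-1-ol | C#CCO | starting material
4 | dimethyl[(1E)-3-(dimethylalumanyloxy)-2-methylprop-1-en-1-yl]alumane (alkenylalane, not isolated) | C[Al](C)/C=C(\C)CO[Al](C)C | intermediate
5 | (2E,5Z)-2,6-dimethylocta-2,5-dien-7-yn-1-ol | C#C/C(C)=C\C/C=C(\C)CO | intermediate
6 | (2E,5Z)-2,6-dimethylocta-2,5,7-trien-1-ol | C=C/C(C)=C\C/C=C(\C)CO | intermediate
7 | (2E,5Z)-1-bromo-2,6-dimethylocta-2,5,7-triene | C=C/C(C)=C\C/C=C(\C)CBr | intermediate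
8 | 3-methylbutan-2-one | CC(=O)C(C)C | starting material
9 | lithium 3-methylbut-1-en-2-olate (not isolated) | [Li+].[O-]C(=C)C(C)C | intermediate
10 | (6E,9Z)-2,6,10-trimethyldodeca-6,9,11-trien-3-one | C=C/C(C)=C\C/C=C(\C)CCC(=O)C(C)C | intermediate
11 | ring-A-closed C1 carbocation with the C4 oxygen bound to the methylaluminate of the C2-symmetric bis(sulfonamide); ligand stereocentres left unspecified in the SMILES of 11 and 12; C4 and C5 configured as in 13; not isolated | C=C/C(C)=C\C[C@@H]1[C+](C)CC[C@@]1(O[Al-]2(C)N(S(=O)(=O)C(F)(F)F)C(c3ccccc3)C(c3ccccc3)N2S(=O)(=O)C(F)(F)F)C(C)C | intermediate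
12 | bicyclic C7–C8–C9 allyl cation with the C4 oxygen bound to the same aluminate; C1, C4, C5 configured as in 13; not isolated | CC1=CC[C@@]2(C)CC[C@@](O[Al-]3(C)N(S(=O)(=O)C(F)(F)F)C(c4ccccc4)C(c4ccccc4)N3S(=O)(=O)C(F)(F)F)(C(C)C)[C@@H]2C[CH+]1 | intermediate
13 | (1R,4R,5R)-dauca-6,8-dien-4-ol = (3R,3aR,8aR)-6,8a-dimethyl-3-(propan-2-yl)-1,2,3,3a,8,8a-hexahydroazulen-3-ol; 4-OH β, H5 α, trans-fused | CC1=CC[C@@]2(C)CC[C@@](O)(C(C)C)[C@@H]2C=C1 | intermediate
14 | (1R,4R,5R,8R,9S)-8,9-epoxydauc-6-en-4-ol; 8α,9α-epoxide, 4-OH β, H5 α | C[C@]12O[C@H]1C[C@@]3(C)CC[C@@](O)(C(C)C)[C@@H]3C=C2 | intermediate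
15 | 4-hydroxy-3-methoxybenzoic acid (vanillic acid) | COc1cc(C(=O)O)ccc1O | starting material
16 | (1R,4R,5S,6S,9S)-4,9-dihydroxydauc-7-en-6-yl 4-hydroxy-3-methoxybenzoate = [(3R,3aS,4S,7S,8aR)-3,7-dihydroxy-6,8a-dimethyl-3-(propan-2-yl)-1,2,3,3a,4,7,8,8a-octahydroazulen-4-yl] 4-hydroxy-3-methoxybenzoate | COc1cc(C(=O)O[C@H]2C=C(C)[C@@H](O)C[C@@]3(C)CC[C@@](O)(C(C)C)[C@H]23)ccc1O | target

**Step count and risk**

Total step count: 8. Longest linear sequence: 8 steps (1 → 2 → 5 → 6 → 7 → 10 → 13 → 14 → 16).

Most likely to fail, in this order: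

**Step 6 (bicyclisation).** The first closure is a strained five-membered Prins closure with the tether on the more substituted olefin carbon. The cascade can stop after ring A by proton loss, the alkoxide can trap the allyl cation as a 4,7-ether, the ketone can attack the diene instead, and neither the trans fusion nor the enantioselectivity has direct precedent.
Fallback, setting out from 10 and coming back at 13: the ketone is turned into a covalently bound chiral initiator. Ketalisation of 10 with (2R,4R)-pentane-2,4-diol (p-toluenesulfonic acid, benzene, water removal) gives the (2R,4R)-pentane-2,4-diol ketal F1. TiCl4 with 2,6-di-tert-butylpyridine in CH2Cl2 at −78 °C opens it to an oxocarbenium ion that starts the same two ring closures (Johnson-type ketal-initiated polyene cyclisation). This ion has no carbonyl-ene exit, and the auxiliary, not the Lewis acid, chooses the olefin face (the enantiomeric diol is used if needed). The product is the C4 hydroxyalkyl ether F2. Dess–Martin oxidation gives the β-alkoxy ketone F3, and K2CO3 in MeOH releases 13 by β-elimination.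

**Step 8 (palladium-catalysed addition of vanillic acid).** Ionisation needs palladium on the hindered β face, attack could go to C8, the phenol could be allylated, and free acid can open the epoxide without control.
Fallback, setting out from 14 and coming back at 16: two ionic displacements replace the metal-mediated double inversion. LiBr with AcOH in THF at 0 °C opens the vinyl epoxide; after allylic equilibration this gives the 6β-bromo-9α-hydroxy-dauc-7-en-4β-ol F9. The caesium carboxylate of 15 (from CsHCO3, 1 equiv, DMF, 0 °C) then displaces the secondary allylic bromide by SN2 with inversion to give 16.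

**Step 7 (epoxidation).** The peracid could attack C6=C7 (possibly directed by the 4-hydroxyl) or the β face, and the trisubstituted vinyl epoxide is acid-labile.
Fallback, setting out from 13 and coming back at 16: both ring-B oxygens are introduced in one suprafacial cycloaddition. Photooxygenation (O2, 5,10,15,20-tetraphenylporphyrin, hν, CH2Cl2, −40 °C) adds singlet oxygen [4+2] to the α face of the diene to give the 6α,9α-endoperoxide F4. Thiourea in MeOH reduces it to the cis-triol F5. TBSCl with imidazole silylates the less hindered 9-hydroxyl to give the 9-O-silyl ether F6. Steglich esterification (dicyclohexylcarbodiimide, 4-(dimethylamino)pyridine) with 4-(tert-butyldimethylsilyloxy)-3-methoxybenzoic acid F7 (from 15, TBSCl and imidazole, then K2CO3 in MeOH) gives the bis-silyl ester F8. Bu4NF buffered with AcOH removes both silyl groups to give 16.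

**Further compounds**

F1 | step 6 | (2R,4R)-pentane-2,4-diol ketal of 10: (4R,6R)-4,6-dimethyl-2-(propan-2-yl)-2-[(3E,6Z)-3,7-dimethylnona-3,6,8-trien-1-yl]-1,3-dioxane | C=C/C(C)=C\C/C=C(\C)CCC1(C(C)C)O[C@H](C)C[C@@H](C)O1
F2 | step 6 | 4-O-[(2R,4R)-4-hydroxypentan-2-yl] ether of 13 | CC1=CC[C@@]2(C)CC[C@@](O[C@H](C)C[C@@H](C)O)(C(C)C)[C@@H]2C=C1
F3 | step 6 | 4-O-[(2R)-4-oxopentan-2-yl] ether of 13 | CC1=CC[C@@]2(C)CC[C@@](O[C@H](C)CC(C)=O)(C(C)C)[C@@H]2C=C1
F4 | step 7 | (1R,4R,5S,6S,9S)-6,9-epidioxydauc-7-en-4-ol (6α,9α-endoperoxide) | CC1=C[C@@H]2OO[C@H]1C[C@@]3(C)CC[C@@](O)(C(C)C)[C@H]23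
F5 | step 7 | (1R,4R,5S,6S,9S)-dauc-7-ene-4,6,9-triol (4β,6α,9α) | O[C@H]1C=C(C)[C@@H](O)C[C@@]2(C)CC[C@@](O)(C(C)C)[C@H]12
F6 | step 7 | 9-O-(tert-butyldimethylsilyl) ether of F5 | O[C@H]1C=C(C)[C@@H](O[Si](C)(C)C(C)(C)C)C[C@@]2(C)CC[C@@](O)(C(C)C)[C@H]12
F7 | step 7 | 4-(tert-butyldimethylsilyloxy)-3-methoxybenzoic acid | COc1cc(C(=O)O)ccc1O[Si](C)(C)C(C)(C)C
F8 | step 7 | 9-O-silyl, phenol-O-silyl derivative of 16 | COc1cc(C(=O)O[C@H]2C=C(C)[C@@H](O[Si](C)(C)C(C)(C)C)C[C@@]3(C)CC[C@@](O)(C(C)C)[C@H]23)ccc1O[Si](C)(C)C(C)(C)C
F9 | step 8 | 6β-bromo-dauc-7-ene-4β,9α-diol | Br[C@@H]1C=C(C)[C@@H](O)C[C@@]2(C)CC[C@@](O)(C(C)C)[C@H]12
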